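**Retrosynthetic overview**

1. The target is a (2R)-2H-chromene (benzene ring A fused to pyran ring B) with methyl and CH2O-feruloyl on C2, acetyl on C6 and methoxy on C8. The last operation only uncaps the ferulate phenol.
2. Feature used: the O1–C2 bond and the ester O–CH2 bond lie on neighbouring carbons, C2 and its exocyclic CH2. These two carbons are read as the terminal C=CH2 of a 3-methylbuta-1,3-dienyl chain on C4a, with C3=C4 as its inner alkene.
3. Key disconnection: both C–O bonds are cut at once, giving an E-dienylphenol and 4-O-acetylferulic acid, joined by an oxidative, enantioselective palladium 1,2-oxyacyloxylation. Ring B is the only ring formed, in that step, on the preformed ring A.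
4. The dienylphenol is cut at C4a–C4 (Suzuki–Miyaura) into 5-iodoacetovanillone and the E-dienyl pinacolboronate from 2-methylbut-1-en-3-yne. The acid partner comes from ferulic acid by O-acetylation.

Key step: step 5

Assumption: the sense of induction of the chiral ligand cannot be derived on paper; the ligand enantiomer that furnishes the (2R) product in a first experiment is the one used.

**Route**

Step 1
Reactants: 1 acetovanillone
Product: 2 1-(4-hydroxy-3-iodo-5-methoxyphenyl)ethanone (5-iodoacetovanillone)
Conditions: N-iodosuccinimide (1.05 equiv), TsOH·H2O (10 mol %), MeCN, rt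
Reagents that add atoms: N-iodosuccinimide, O=C1CCC(=O)N1I
Why: Electrophilic aromatic iodination goes to the only open position ortho to the phenol (also meta to the acetyl group), and the acidic conditions avoid the haloform reaction that basic iodine would start at the methyl ketone.

Step 2
Reactants: 3 2-methylbut-1-en-3-yne
Product: 4 2-[(1E)-3-methylbuta-1,3-dien-1-yl]-4,4,5,5-tetramethyl-1,3,2-dioxaborolane
Conditions: pinacolborane (1.0 equiv), Cp2Zr(H)Cl (5 mol %), Et3N (5 mol %), neat, sealed tube, 50 °C
Reagents that add atoms: pinacolborane, CC1(C)OBOC1(C)C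
Why: Zirconium-catalysed hydroboration adds H–B syn and anti-Markovnikov across the terminal alkyne, which reacts much faster than the conjugated 1,1-disubstituted alkene, so the E-dienylboronate should result.

Step 3
Reactants: 2 5-iodoacetovanillone; 4 E-dienyl pinacolboronate
Product: 5 1-{4-hydroxy-3-methoxy-5-[(1E)-3-methylbuta-1,3-dien-1-yl]phenyl}ethanone
Conditions: Pd(PPh3)4 (5 mol %), K2CO3 (3 equiv), 1,4-dioxane/H2O, 80 °C; mild acidic work-up
Reagents that add atoms: none
Why: Suzuki–Miyaura coupling of an aryl iodide with an alkenylboronate keeps the E geometry and tolerates the ketone and the free ortho phenol, which is carried as its phenoxide.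

Step 4
Reactants: 6 ferulic acid
Product: 7 (2E)-3-[4-(acetyloxy)-3-methoxyphenyl]prop-2-enoic acid (4-O-acetylferulic acid)
Conditions: Ac2O, aq NaOH, 0 °C to rt; then aq HCl
Reagents that add atoms: acetic anhydride, CC(=O)OC(C)=O
Why: Schotten–Baumann O-acetylation caps the phenoxide in cold aqueous alkali, while water returns any mixed anhydride to the carboxylate, so only the phenol stays acylated.

Step 5
Reactants: 5 dienylphenol; 7 4-O-acetylferulic acid
Product: 8 [(2R)-6-acetyl-8-methoxy-2-methyl-2H-chromen-2-yl]methyl (2E)-3-[4-(acetyloxy)-3-methoxyphenyl]prop-2-enoate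
Conditions: Pd(OAc)2 (10 mol %), 4-tert-butyl-2-[2-(p-tolylsulfinyl)phenyl]-4,5-dihydrooxazole (12 mol %; the like diastereomer, of the enantiomeric series that gives the (2R) product), 2,6-dimethyl-1,4-benzoquinone (1.5 equiv), 7 (2 equiv), iPr2NEt (10 mol %), 1,4-dioxane, 40 °C, dark
Reagents that add atoms: none
Why: Proposed new method: divalent palladium bearing the chiral sulfoxide–oxazoline binds the terminal 1,1-disubstituted alkene of 5, the carboxylate of 7 attacks the CH2 terminus anti to the metal, and the allyl complex spanning C2–C3–C4 then passes through its C4-bound (benzylic) sigma form, in which rotation about C3–C4 moves the aryl group from syn to anti so that the phenol oxygen can reach C2. The phenoxide attacks C2 anti to palladium, which closes ring B in the 6-endo allylic mode (the C3=C4 alkene ends inside the ring), and the zerovalent palladium released is returned to the divalent state by the quinone. The closest known reactions are the palladium/quinone 1,4-diacyloxylation and intramolecular 1,4-oxyacyloxylation of conjugated dienes, together with oxidative chroman and 2H-chromene syntheses in which a phenol captures an allylpalladium complex; the new elements are the 1,2-mode with an external acid and the ligand control. The C2 stereocentre is controlled by the ligand on palladium, which selects the alkene face at acyloxypalladation (or, if that step is reversible, the faster-closing diastereomeric allyl complex); since the C4 sigma passage turns the other face of C2 toward the metal and the closure is anti, the ring oxygen arrives on the C2 face that palladium first occupied. The step needs 1,2- over 1,4-regioselectivity, secured because phenoxide attack at C4 would give a four-membered ring, and it needs acyloxylation to precede ring closure, secured because the E geometry keeps the phenol away from C2 until the allyl complex has formed and isomerised. Excess 7 outcompetes the acetate of the precatalyst, and the mild, dark conditions avoid electrocyclic ring opening of the 2H-chromene, which would racemise C2.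

Step 6
Reactants: 8 O-acetyl chromene ester
Product: 9 [(2R)-6-acetyl-8-methoxy-2-methyl-2H-chromen-2-yl]methyl (2E)-3-(4-hydroxy-3-methoxyphenyl)prop-2-enoate (target)
Conditions: pyrrolidine (3 equiv), CH2Cl2, 0 °C to rt, dark
Reagents that add atoms: none
Why: Aminolysis of an aryl acetate by a secondary amine is much faster than cleavage of, or conjugate addition to, the alkyl cinnamate, and the room-temperature, light-protected conditions should leave the C2 stereocentre untouched.

**Compound list**

1 | acetovanillone, 1-(4-hydroxy-3-methoxyphenyl)ethanone | CC(=O)c1ccc(O)c(OC)c1 | starting material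
2 | 1-(4-hydroxy-3-iodo-5-methoxyphenyl)ethanone | CC(=O)c1cc(I)c(O)c(OC)c1 | intermediate
3 | 2-methylbut-1-en-3-yne | C=C(C)C#C | starting material
4 | 2-[(1E)-3-methylbuta-1,3-dien-1-yl]-4,4,5,5-tetramethyl-1,3,2-dioxaborolane | CC(=C)/C=C/B1OC(C)(C)C(C)(C)O1 | intermediate
5 | 1-{4-hydroxy-3-methoxy-5-[(1E)-3-methylbuta-1,3-dien-1-yl]phenyl}ethanone | CC(=O)c1cc(/C=C/C(C)=C)c(O)c(OC)c1 | intermediate
6 | ferulic acid, (2E)-3-(4-hydroxy-3-methoxyphenyl)prop-2-enoic acid | COc1cc(/C=C/C(=O)O)ccc1O | starting material
7 | 4-O-acetylferulic acid, (2E)-3-[4-(acetyloxy)-3-methoxyphenyl]prop-2-enoic acid | CC(=O)Oc1ccc(/C=C/C(=O)O)cc1OC | intermediate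
8 | [(2R)-6-acetyl-8-methoxy-2-methyl-2H-chromen-2-yl]methyl (2E)-3-[4-(acetyloxy)-3-methoxyphenyl]prop-2-enoate | CC(=O)Oc1ccc(/C=C/C(=O)OC[C@@]2(C)C=Cc3cc(C(C)=O)cc(OC)c3O2)cc1OC | intermediate
9 | [(2R)-6-acetyl-8-methoxy-2-methyl-2H-chromen-2-yl]methyl (2E)-3-(4-hydroxy-3-methoxyphenyl)prop-2-enoate | COc1cc(/C=C/C(=O)OC[C@@]2(C)C=Cc3cc(C(C)=O)cc(OC)c3O2)ccc1O | target

**Step count and risks**

Total steps: 6. Longest linear sequence: 4 (steps 1, 3, 5, 6).

Steps most likely to fail:

1. Step 5 (proposed new method). The phenol may add to the styrene alkene by 5-endo oxypalladation before the carboxylate is delivered, a second carboxylate may capture the allyl complex at C4 in the 1,4-mode, or the ligand may give poor facial selectivity. The fallback uses known chemistry, sets out from 1 and returns at 8.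
 - Ethynylmagnesium bromide is added to commercial 1-[(tert-butyldimethylsilyl)oxy]propan-2-one (THF, 0 °C) to give racemic 1-[(tert-butyldimethylsilyl)oxy]-2-methylbut-3-yn-2-ol F1.
 - LiHMDS and ClCO2Me (THF, −78 °C) convert it into racemic 1-[(tert-butyldimethylsilyl)oxy]-2-methylbut-3-yn-2-yl methyl carbonate F2.
 - Copper-catalysed propargylic etherification of 1 with F2 (CuCl2, DBU, MeCN, 0 °C) should give racemic 1-[4-({1-[(tert-butyldimethylsilyl)oxy]-2-methylbut-3-yn-2-yl}oxy)-3-methoxyphenyl]ethanone F3.
 - Heating (xylene, 140 °C) brings about aryl propargyl Claisen rearrangement to the only free ortho position, 1,5-hydrogen shift and oxa-6π ring closure, giving racemic 1-(2-{[(tert-butyldimethylsilyl)oxy]methyl}-8-methoxy-2-methyl-2H-chromen-6-yl)ethanone F4.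
 - TBAF in THF liberates racemic 1-[2-(hydroxymethyl)-8-methoxy-2-methyl-2H-chromen-6-yl]ethanone F5.
 - Preparative HPLC on a chiral stationary phase separates 1-[(2R)-2-(hydroxymethyl)-8-methoxy-2-methyl-2H-chromen-6-yl]ethanone F6.
 - Steglich esterification of F6 with 7 (EDC·HCl, DMAP, CH2Cl2, rt) gives 8.

2. Step 3. The arylpalladium intermediate may insert into the diene already formed, with the ortho phenoxide then trapping the resulting allyl complex, and the dienylboronate may protodeboronate in hot aqueous base. The fallback masks the phenol, sets out from 2 and returns at 5.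
 - 2 is silylated (TBSCl, imidazole, DMF) to 1-{4-[(tert-butyldimethylsilyl)oxy]-3-iodo-5-methoxyphenyl}ethanone F7.
 - F7 is coupled with 4 (Pd(PPh3)4, K3PO4, toluene/H2O, 70 °C) to 1-{4-[(tert-butyldimethylsilyl)oxy]-3-methoxy-5-[(1E)-3-methylbuta-1,3-dien-1-yl]phenyl}ethanone F8.
 - F8 is desilylated (TBAF, AcOH, THF, 0 °C) to 5 without acid, which would cyclise the diene onto the phenol.

3. Step 6. Aminolysis may not stop at the aryl acetate, with the amine also adding to the cinnamate alkene or cleaving the cinnamate ester. The fallback replaces the acyl cap by a silyl cap that is removed with fluoride; it sets out from 6 and returns at 9.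
 - 6 is bis-silylated (TBSCl, imidazole, DMF) to tert-butyldimethylsilyl (2E)-3-{4-[(tert-butyldimethylsilyl)oxy]-3-methoxyphenyl}prop-2-enoate F9.
 - The silyl ester of F9 is cleaved in the same flask (aq K2CO3, THF/MeOH) to (2E)-3-{4-[(tert-butyldimethylsilyl)oxy]-3-methoxyphenyl}prop-2-enoic acid F10.
 - F10 takes the place of 7 under the conditions of step 5 and should give [(2R)-6-acetyl-8-methoxy-2-methyl-2H-chromen-2-yl]methyl (2E)-3-{4-[(tert-butyldimethylsilyl)oxy]-3-methoxyphenyl}prop-2-enoate F11.
 - TBAF buffered with AcOH (THF, 0 °C) then gives 9.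

**Further compounds**

F1 | step 5 | racemic 1-[(tert-butyldimethylsilyl)oxy]-2-methylbut-3-yn-2-ol | CC(O)(CO[Si](C)(C)C(C)(C)C)C#C
F2 | step 5 | racemic 1-[(tert-butyldimethylsilyl)oxy]-2-methylbut-3-yn-2-yl methyl carbonate | COC(=O)OC(C)(CO[Si](C)(C)C(C)(C)C)C#C
F3 | step 5 | racemic 1-[4-({1-[(tert-butyldimethylsilyl)oxy]-2-methylbut-3-yn-2-yl}oxy)-3-methoxyphenyl]ethanone | CC(=O)c1ccc(OC(C)(CO[Si](C)(C)C(C)(C)C)C#C)c(OC)c1
F4 | step 5 | racemic 1-(2-{[(tert-butyldimethylsilyl)oxy]methyl}-8-methoxy-2-methyl-2H-chromen-6-yl)ethanone | CC(=O)c1cc2C=CC(C)(CO[Si](C)(C)C(C)(C)C)Oc2c(OC)c1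
F5 | step 5 | racemic 1-[2-(hydroxymethyl)-8-methoxy-2-methyl-2H-chromen-6-yl]ethanone | CC(=O)c1cc2C=CC(C)(CO)Oc2c(OC)c1
F6 | step 5 | 1-[(2R)-2-(hydroxymethyl)-8-methoxy-2-methyl-2H-chromen-6-yl]ethanone | OC[C@@]1(C)C=Cc2cc(C(C)=O)cc(OC)c2O1
F7 | step 3 | 1-{4-[(tert-butyldimethylsilyl)oxy]-3-iodo-5-methoxyphenyl}ethanone | CC(=O)c1cc(I)c(O[Si](C)(C)C(C)(C)C)c(OC)c1
F8 | step 3 | 1-{4-[(tert-butyldimethylsilyl)oxy]-3-methoxy-5-[(1E)-3-methylbuta-1,3-dien-1-yl]phenyl}ethanone | CC(=O)c1cc(/C=C/C(C)=C)c(O[Si](C)(C)C(C)(C)C)c(OC)c1
F9 | step 6 | tert-butyldimethylsilyl (2E)-3-{4-[(tert-butyldimethylsilyl)oxy]-3-methoxyphenyl}prop-2-enoate | COc1cc(/C=C/C(=O)O[Si](C)(C)C(C)(C)C)ccc1O[Si](C)(C)C(C)(C)C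
F10 | step 6 | (2E)-3-{4-[(tert-butyldimethylsilyl)oxy]-3-methoxyphenyl}prop-2-enoic acid | COc1cc(/C=C/C(=O)O)ccc1O[Si](C)(C)C(C)(C)C
F11 | step 6 | [(2R)-6-acetyl-8-methoxy-2-methyl-2H-chromen-2-yl]methyl (2E)-3-{4-[(tert-butyldimethylsilyl)oxy]-3-methoxyphenyl}prop-2-enoate | COc1cc(/C=C/C(=O)OC[C@@]2(C)C=Cc3cc(C(C)=O)cc(OC)c3O2)ccc1O[Si](C)(C)C(C)(C)C
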